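The constant in dispute is the first-order rate constant at which complex with one exchanged disappears, and two chemists read it differently from the same runs.

| flask | starting complex | incoming ligand | capture agent | remark | time |
|---|---|---|---|---|---|
| Wednesday's | 44 mM | 52 mM | 44 mM | run made earlier |  |
| Sunday's | 44 mM | 230 mM | 44 mM | run made earlier |  |
| violet | 44 mM | 35.2 mM | 44.0 mM |  | 30 min |
| green | 44 mM | 88.0 mM | 44.0 mM |  | 30 min |
| red | 44 mM | 176 mM | 44.0 mM |  | 30 min |

| run | time / min | complex with one exchanged / % | complex with two exchanged / % | starting complex / % |
|---|---|---|---|---|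
| Wednesday's | 1.50 | 20 | 0 | 72 |
| Wednesday's | 3.00 | 30 | 4 | 62 |
| Wednesday's | 5.00 | 29 | 4 | 47 |
| Wednesday's | 8.00 | 31 | 6 | 35 |
| Wednesday's | 12.0 | 24 | 4 | 26 |
| Wednesday's | 20.0 | 16 | 4 | 12 |
| Sunday's | 1.33 | 54 | 9 | 29 |
| Sunday's | 4.00 | 42 | 14 | 5 |
| Sunday's | 8.00 | 22 | 19 | 3 |
| Sunday's | 12.0 | 8 | 15 | 0 |
| Sunday's | 15.0 | 8 | 13 | 0 |
| Sunday's | 20.0 | 1 | 6 | 0 |

(standard deviation of a reading: 2 percentage points)

- the numbers in the tables scatter by 2 percentage points (one standard deviation)

* how much complex with one exchanged is there at the end, in percent of the starting complex charged: for each flask in turn (violet, green, red)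

The first chemist takes it as flat, a pseudo-first-order constant. I take the second view: capture agent is charged level with starting complex, so it stands in no excess, and the drain should shrink with the capture agent left.

Suppose each complex missing from Wednesday's table took one capture agent. Then the share of capture agent left equals the visible sum. That sum falls from 80.0% to 54.0% between 5.00 min and 12.0 min, a loss of 0.0371 min⁻¹. Dividing by the mean one-exchanged share and the mean capture share gives a reading of 0.209 min⁻¹, the capture constant at full charge κ: the drain when capture agent stands at its charge.

For green, Wednesday's loss of starting complex, scaled by ligand, gives a feed half-life of 4.23 min, short against 30 min, so I treat the feed as instantaneous.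

In the first round, capture agent left equals one-exchanged complex, and the hyperbola 1/(1 + κt) gives 13.8%. A flat κ would give 0.189%.

For the second round I put that answer back: capture agent left exceeds one-exchanged complex by the share b gone onward. Wednesday's top two-exchanged reading, scaled by ligand, gives b = 10.2%. Integrating gives bs/(1 − s), with s = (1 − b)exp(−κbt), so I commit to 9.18% in green.

The first chemist's forecast, from “One-exchanged complex disappears at about 0.2 min⁻¹ in both runs”, reads 4%, 1.5% and 0.3% for violet, green and red.

The flasks give 9.51%, 9.17% and 1.53%.

    complex with one exchanged + incoming ligand ⇌ leaving ligand + complex with two exchanged (K = 4.60, k = 0.00986 M⁻¹ s⁻¹)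
    leaving ligand → by-product carried off (k = 0.00562 s⁻¹)
    complex with two exchanged + incoming ligand ⇌ leaving ligand + complex with three exchanged (K = 6.10, k = 0.0152 M⁻¹ s⁻¹)
    complex with one exchanged + capture agent → trapped intermediate (k = 0.0646 M⁻¹ s⁻¹)
    incoming ligand → decomposition product (k = 2.60 × 10⁻⁶ s⁻¹)
    starting complex + incoming ligand ⇌ leaving ligand + complex with one exchanged (K = 8.20, k = 0.0704 M⁻¹ s⁻¹)

In green, the half-life of one-exchanged complex by capture alone, at charged amounts, is 4.1 min, shorter than the 13 min of the forward onward step alone. A flat constant fits the stretch where capture agent stands near its charge, which is the condition that capture half-life is reckoned for. In red, two- and three-exchanged complexes together make b = 38.7%, so the same rule gives 2.22%, where red holds 1.53%.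

(All runs are calculated with constants of no real substance; scatter was added.)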